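**Plan**

- Retrosynthetic cuts: (i) the bond from the quaternary carbon to the tetrahydrofuran (tertiary radical plus butenolide); (ii) in the hydroazulene, the CH2–CMe2 bond and the ring-fusion C–C bond, made together by a [2+2] photocycloaddition, with a temporary bond between the ring-fusion carbon and the future CH2 that is then cleaved by retro-aldol (de Mayo); (iii) the quaternary carbon–dione bond (Claisen).
- Enabling feature: in the seven-membered ring the methylidene carbon and the CH2 beside CMe2 are 1,4-related across CH2CH2, so the ring is a latent cycloheptane-1,4-dione, i.e. a cyclopentane-1,3-dione enol ether plus an alkene. The CMe2–CH(ring fusion) pair is a prenyl-type alkene held three atoms (through the quaternary carbon) from C2 of the dione, which closes the cyclopentane by 1,5-closure.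
- Forward order: Claisen (quaternary carbon) → iodoether (temporary ring) → photocycloaddition (cyclopentane and cyclobutane) → zinc-triggered fragmentation (seven-membered ring) → acid, methylidene, deoxygenation → radical coupling to a butenolide → lactone remodelled into the acetoxytetrahydrofuran side chain.
- Stereochemistry: a catalyst-set carbinol gives the quaternary carbon by chair Claisen. That carbon, locked in the iodoether ring, sets the CH–CMe2 ring-fusion centre; the second ring-fusion CH comes from convex-face protonation. The quaternary carbon is re-formed, together with the adjacent tetrahydrofuran carbon, in the radical addition (convex face, anti to the acetal). The next ring carbon comes from a trans aldol, the side-chain carbinol from Felkin–Anh addition then Jocic inversion, and the acetal carbon from acetylation trans to its neighbour.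

Key step: step 5

Remark: geranial is used as the pure E isomer. Centres that are erased later (the two iodoether carbons in 6 and 7, the acetal carbon in 17–24) are drawn as the expected major isomer.
Abbreviation: Az = (1R,3aR,8aS)-1,4,4-trimethyl-8-methylidenedecahydroazulen-1-yl.

**Route**

Step 1
Reactants: 1 geranial
Product: 2 (2R,3E)-4,8-dimethylnona-3,7-dien-2-ol
Conditions: Me2Zn, (+)-MIB (5 mol %), toluene, 0 °C
Reagents that add atoms: dimethylzinc, C[Zn]C
Why: Amino-alcohol-catalysed enantioselective addition of a dialkylzinc to an aldehyde; the (+)-ligand should deliver methyl to the Re face of the enal carbonyl, which sets the 2R carbinol centre, and organozincs add 1,2 only.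

Step 2
Reactants: 2 (2R,3E)-4,8-dimethylnona-3,7-dien-2-ol; 3 cyclopentane-1,3-dione
Product: 4 3-{[(2S,3E)-4,8-dimethylnona-3,7-dien-2-yl]oxy}cyclopent-2-en-1-one
Conditions: PPh3, DIAD, THF, 0 °C to rt
Reagents that add atoms: none
Why: Mitsunobu O-alkylation of the acidic cyclic 1,3-dione proceeds by SN2 with inversion (2R alcohol to 2S vinylogous ester) and avoids acid that could ionise the allylic C–O bond.

Step 3
Reactants: 4 3-{[(2S,3E)-4,8-dimethylnona-3,7-dien-2-yl]oxy}cyclopent-2-en-1-one
Product: 5 2-[(2E,4R)-4,8-dimethylnona-2,7-dien-4-yl]cyclopentane-1,3-dione (mainly as its enol)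
Conditions: xylene, 140 °C, sealed tube
Reagents that add atoms: none
Why: Thermal Claisen ([3,3]) rearrangement of the 3-allyloxy enone through a chair transition state with the carbinol methyl equatorial should transfer the C–O stereocentre to the new quaternary carbon (4R) and give the E-propenyl group.

Step 4
Reactants: 5 2-[(2E,4R)-4,8-dimethylnona-2,7-dien-4-yl]cyclopentane-1,3-dione
Product: 6 (2S,3S)-2-[(1R)-1-iodoethyl]-3-methyl-3-(4-methylpent-3-en-1-yl)-2,3,5,6-tetrahydro-4H-cyclopenta[b]furan-4-one
Conditions: I2, NaHCO3, MeCN, 0 °C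
Reagents that add atoms: iodine, II
Why: Iodoetherification of a 2-allyl-1,3-dione: the enol oxygen opens the iodonium ion of the propenyl group by 5-exo anti addition, which locks the quaternary carbon in a dihydrofuran (temporary ring) and masks the propenyl alkene, while the remote trisubstituted alkene has no nucleophile in reach.

Step 5
Reactants: 6 (2S,3S)-2-[(1R)-1-iodoethyl]-3-methyl-3-(4-methylpent-3-en-1-yl)-2,3,5,6-tetrahydro-4H-cyclopenta[b]furan-4-one
Product: 7 tetracyclic photoadduct: cyclopentanone, iodoethyl-tetrahydrofuran, new cyclobutane (with the CMe2 carbon) and new cyclopentane around the two former enol ether carbons; cyclobutane on the face of the former methylpentenyl arm, anti to the ring methyl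
Conditions: hν (350–366 nm, uranium-glass filter), degassed MeCN, 0 °C
Reagents that add atoms: none
Why: Light excites the cyclic β-alkoxy enone (vinylogous ester) to its triplet, which adds to the tethered trisubstituted alkene in an intramolecular enone–alkene [2+2] photocycloaddition, the first half of a de Mayo sequence; the closest known reaction type is the photocycloaddition of enol derivatives of 2-(pent-4-enyl)cyclopentane-1,3-diones that leads to hydroazulenediones. The first bond joins the enone α-carbon (the future ring-fusion CH beside the methylidene carbon) to the alkene CH and closes the cyclopentane in a 5-exo (1,5, rule-of-five) mode; the resulting 1,4-biradical then closes the four-membered ring between the oxygenated carbon and the CMe2 carbon, so the straight (bicyclo[3.2.0]) adduct is expected, not the crossed one. The new CH–CMe2 stereocentre is controlled by the quaternary carbon through the temporary dihydrofuran ring: the ring holds the methylpentenyl arm on one face of the flat enol ether, the alkene can reach only that face, and the cyclobutane is cis-fused to both five-membered rings by geometry. The step needs chemoselectivity for the enone chromophore over the C–I bond and the propenyl group: irradiation above 350 nm, where the alkyl iodide does not absorb, and fast intramolecular trapping should secure the first, and the propenyl alkene is masked in the iodoether. The strain stored in the alkoxycyclobutane drives the bond cleavage of step 6.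

Step 6
Reactants: 7 tetracyclic photoadduct
Product: 9 (1R,3aR,8aR)-1,4,4-trimethyl-1-[(1E)-prop-1-en-1-yl]perhydroazulene-5,8-dione (cis-fused), via cyclobutanol 8 (not isolated)
Conditions: Zn dust, AcOH, THF, 0 °C
Reagents that add atoms: none
Why: Zinc reduces the C–I bond and the β-alkoxy organozinc eliminates (Boord-type reductive elimination), which restores the propenyl group and frees the cyclobutanolate; ring strain then drives the retro-aldol (de Mayo) cleavage of the bond between the carbinol carbon and the ring-fusion carbon to the cycloheptane-1,4-dione, and acetic acid should protonate the zinc enolate on the convex face (that of the neighbouring ring-fusion hydrogen) to give the cis ring fusion without equilibration.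

Step 7
Reactants: 9 (1R,3aR,8aR)-1,4,4-trimethyl-1-[(1E)-prop-1-en-1-yl]perhydroazulene-5,8-dione
Product: 10 (1S,3aR,8aR)-1,4,4-trimethyl-5,8-dioxoperhydroazulene-1-carboxylic acid
Conditions: RuCl3·xH2O (cat.), NaIO4, CCl4/MeCN/H2O, rt
Reagents that add atoms: sodium periodate, [Na+].[O-]I(=O)(=O)=O; water, O
Why: Ruthenium tetroxide oxidation (Sharpless conditions) cleaves the only C=C bond left, the propenyl group, to the carboxylic acid on the quaternary carbon; ketones are inert and the medium does not enolise the ring-fusion centre.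

Step 8
Reactants: 10 (1S,3aR,8aR)-1,4,4-trimethyl-5,8-dioxoperhydroazulene-1-carboxylic acid
Product: 11 (1S,3aR,8aS)-1,4,4-trimethyl-8-methylidene-5-oxoperhydroazulene-1-carboxylic acid
Conditions: Zn, CH2Br2, TiCl4 (excess), THF/CH2Cl2, 0 °C to rt
Reagents that add atoms: dibromomethane, BrCBr
Why: Lombardo methylenation is non-basic, so the epimerisable ring-fusion centre is kept, and it should select the ketone flanked by CH and CH2 over the neopentyl ketone beside the gem-dimethyl carbon; the free acid is tolerated with excess reagent.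

Step 9
Reactants: 11 (1S,3aR,8aS)-1,4,4-trimethyl-8-methylidene-5-oxoperhydroazulene-1-carboxylic acid
Product: 13 (1S,3aR,8aS)-1,4,4-trimethyl-8-methylidenedecahydroazulene-1-carboxylic acid, via hydrazone 12 (not isolated)
Conditions: N2H4·H2O, KOH, diethylene glycol, 130 °C then 200 °C; cold acidification to pH 4
Reagents that add atoms: none
Why: Wolff–Kishner reduction (Huang-Minlon procedure) removes the hindered ketone beside the gem-dimethyl carbon; the carboxylate and the unconjugated exocyclic alkene, which now has no enolisable neighbour, should survive hot KOH.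

Step 10
Reactants: 13 (1S,3aR,8aS)-1,4,4-trimethyl-8-methylidenedecahydroazulene-1-carboxylic acid; 14 (5S)-5-{[(1S,2R,5S)-5-methyl-2-(propan-2-yl)cyclohexyl]oxy}furan-2(5H)-one
Product: 15 (4R,5S)-4-Az-5-{[(1S,2R,5S)-5-methyl-2-(propan-2-yl)cyclohexyl]oxy}dihydrofuran-2(3H)-one
Conditions: Ir[dF(CF3)ppy]2(dtbbpy)PF6 (1 mol %), K2HPO4, DMF, blue LEDs, rt
Reagents that add atoms: none
Why: Photoredox decarboxylative Giese reaction: oxidation of the carboxylate and loss of CO2 give the planar tertiary radical, which should add to the butenolide β-carbon through its convex face (opposite the two bonds of the seven-membered ring) and anti to the menthyloxy group, so the quaternary carbon is re-formed with methyl cis to the seven-membered ring and the adjacent lactone carbon is set; tertiary radicals of this cis-perhydroazulene type are known to add to 5-alkoxybutenolides in this sense.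

Step 11
Reactants: 15 (4R,5S)-4-Az-5-(menthyloxy)dihydrofuran-2(3H)-one
Product: 16 (3R,4R,5S)-4-Az-3-(hydroxymethyl)-5-{[(1S,2R,5S)-5-methyl-2-(propan-2-yl)cyclohexyl]oxy}dihydrofuran-2(3H)-one
Conditions: LiN(SiMe3)2, THF, −78 °C; CH2O (gas); AcOH quench
Reagents that add atoms: formaldehyde, C=O
Why: Aldol hydroxymethylation of the lactone lithium enolate occurs anti to the bulky β-substituent (3,4-trans), which places the future side-chain carbon cis to Az once the ring oxygen changes partner in step 12.

Step 12
Reactants: 16 (3R,4R,5S)-4-Az-3-(hydroxymethyl)-5-(menthyloxy)dihydrofuran-2(3H)-one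
Product: 17 methyl (3R,4R,5S)-4-Az-5-methoxytetrahydrofuran-3-carboxylate
Conditions: CSA (cat.), MeOH, 40 °C
Reagents that add atoms: methanol, CO
Why: Acid-catalysed methanolysis of the pseudo-ester (acylal) opens the lactone to the methyl ester and releases the masked aldehyde, which the primary hydroxyl captures as the five-membered cyclic methyl acetal (transacetalisation with loss of menthol); no C–H stereocentre is touched.

Step 13
Reactants: 17 methyl (3R,4R,5S)-4-Az-5-methoxytetrahydrofuran-3-carboxylate
Product: 18 (3R,4R,5S)-4-Az-5-methoxytetrahydrofuran-3-carbaldehyde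
Conditions: iBu2AlH, CH2Cl2, −78 °C; Rochelle salt work-up
Reagents that add atoms: none
Why: Half-reduction of a methyl ester with iBu2AlH at −78 °C stops at the aluminium hemiacetal, which gives the aldehyde on work-up; the aldehyde is used at once to avoid epimerisation at the α-carbon.

Step 14
Reactants: 18 (3R,4R,5S)-4-Az-5-methoxytetrahydrofuran-3-carbaldehyde
Product: 19 (1R)-2,2,2-trichloro-1-[(3R,4R,5S)-4-Az-5-methoxytetrahydrofuran-3-yl]ethanol
Conditions: Cl3CCO2H, Cl3CCO2Na, DMF, 0 °C to rt
Reagents that add atoms: trichloroacetic acid, OC(=O)C(Cl)(Cl)Cl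
Why: Decarboxylative trichloromethylation (first stage of the Corey–Link sequence): trichloromethide adds to the aldehyde under near-neutral conditions and, by the Felkin–Anh model, anti to the ring carbon that bears Az, which should give the R carbinol.

Step 15
Reactants: 19 (1R)-2,2,2-trichloro-1-[(3R,4R,5S)-4-Az-5-methoxytetrahydrofuran-3-yl]ethanol
Product: 21 (2S)-2-hydroxy-2-[(3R,4R,5S)-4-Az-5-methoxytetrahydrofuran-3-yl]acetic acid, via dichloroepoxide 20 (not isolated)
Conditions: NaOH, DME/H2O, 0 °C to rt; then acidify to pH 3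
Reagents that add atoms: sodium hydroxide, [Na+].[OH-]
Why: Jocic–Reeve reaction: the alkoxide closes to the gem-dichloroepoxide, hydroxide opens it at the carbinol carbon with inversion (R to S), and the acyl chloride so formed is hydrolysed, which gives the α-hydroxy acid with the target configuration.

Step 16
Reactants: 21 (2S)-2-hydroxy-2-[(3R,4R,5S)-4-Az-5-methoxytetrahydrofuran-3-yl]acetic acid
Product: 22 methyl (2S)-2-hydroxy-2-[(3R,4R,5S)-4-Az-5-methoxytetrahydrofuran-3-yl]acetate
Conditions: Me3SiCHN2, MeOH/toluene, 0 °C
Reagents that add atoms: (trimethylsilyl)diazomethane, C[Si](C)(C)C=[N+]=[N-]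
Why: Esterification of a carboxylic acid with (trimethylsilyl)diazomethane in methanol is neutral and leaves the secondary alcohol, acetal and alkene untouched.

Step 17
Reactants: 22 methyl (2S)-2-hydroxy-2-[(3R,4R,5S)-4-Az-5-methoxytetrahydrofuran-3-yl]acetate
Product: 23 methyl (2S)-2-acetoxy-2-[(3R,4R,5S)-4-Az-5-methoxytetrahydrofuran-3-yl]acetate
Conditions: Ac2O, pyridine, DMAP (cat.), CH2Cl2, rt
Reagents that add atoms: acetic anhydride, CC(=O)OC(C)=O
Why: DMAP-catalysed acetylation of the secondary alcohol, done before the acetal is opened so that this hydroxyl cannot later compete for the aldehyde carbon.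

Step 18
Reactants: 23 methyl (2S)-2-acetoxy-2-[(3R,4R,5S)-4-Az-5-methoxytetrahydrofuran-3-yl]acetate
Product: 24 methyl (2S)-2-acetoxy-2-[(3R,4R,5S)-4-Az-5-hydroxytetrahydrofuran-3-yl]acetate (lactol, anomers)
Conditions: 1 M HCl (aq)/THF, rt
Reagents that add atoms: water, O
Why: Mild aqueous acid hydrolysis of the cyclic methyl acetal to the lactol; the acetate, the methyl ester and the exocyclic alkene should be stable to dilute acid at room temperature.

Step 19
Reactants: 24 methyl (2S)-2-acetoxy-2-[(3R,4R,5S)-4-Az-5-hydroxytetrahydrofuran-3-yl]acetate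
Product: 25 methyl (2S)-2-acetoxy-2-[(3R,4R,5R)-5-acetoxy-4-Az-tetrahydrofuran-3-yl]acetate (CNP0222222.1)
Conditions: Ac2O, pyridine, DMAP (cat.), CH2Cl2, 0 °C
Reagents that add atoms: acetic anhydride, CC(=O)OC(C)=O
Why: Acetylation of the equilibrating lactol anomers should be fastest on the less hindered anomer, with the oxygen trans to the neighbouring Az group, which gives the anomeric acetate of the target.

**Compound list**

1 | geranial, (2E)-3,7-dimethylocta-2,6-dienal | CC(C)=CCC/C(C)=C/C=O | starting material
2 | (2R,3E)-4,8-dimethylnona-3,7-dien-2-ol | C[C@@H](O)/C=C(\C)CCC=C(C)C | intermediate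
3 | cyclopentane-1,3-dione | O=C1CCC(=O)C1 | starting material
4 | 3-{[(2S,3E)-4,8-dimethylnona-3,7-dien-2-yl]oxy}cyclopent-2-en-1-one | O=C1CCC(O[C@@H](C)/C=C(\C)CCC=C(C)C)=C1 | intermediate
5 | 2-[(2E,4R)-4,8-dimethylnona-2,7-dien-4-yl]cyclopentane-1,3-dione | CC(C)=CCC[C@@](/C=C/C)(C)C1C(=O)CCC1=O | intermediate
6 | (2S,3S)-2-[(1R)-1-iodoethyl]-3-methyl-3-(4-methylpent-3-en-1-yl)-2,3,5,6-tetrahydro-4H-cyclopenta[b]furan-4-one | O=C1CCC2=C1[C@](C)(CCC=C(C)C)[C@@H]([C@H](I)C)O2 | intermediate
7 | tetracyclic iodoether photoadduct (cyclobutane cis-fused to both five-membered rings, anti to the ring methyl) | O=C1CC[C@]2(O[C@H]([C@@H](C)I)[C@@]3(C)CC[C@H]4C2(C)C)[C@@]134 | intermediate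
8 | tricyclic cyclobutanol with restored E-propenyl group (not isolated) | O=C1CC[C@@]2(O)C(C)(C)[C@@H]3CC[C@](C)(/C=C/C)[C@]123 | intermediate
9 | (1R,3aR,8aR)-1,4,4-trimethyl-1-[(1E)-prop-1-en-1-yl]perhydroazulene-5,8-dione | O=C1CCC(=O)C(C)(C)[C@@H]2CC[C@@](/C=C/C)(C)[C@H]12 | intermediate
10 | (1S,3aR,8aR)-1,4,4-trimethyl-5,8-dioxoperhydroazulene-1-carboxylic acid | O=C1CCC(=O)C(C)(C)[C@@H]2CC[C@@](C(=O)O)(C)[C@H]12 | intermediate
11 | (1S,3aR,8aS)-1,4,4-trimethyl-8-methylidene-5-oxoperhydroazulene-1-carboxylic acid | C=C1CCC(=O)C(C)(C)[C@@H]2CC[C@@](C(=O)O)(C)[C@H]12 | intermediate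
12 | hydrazone of 11 (not isolated) | C=C1CCC(=NN)C(C)(C)[C@@H]2CC[C@@](C(=O)O)(C)[C@H]12 | intermediate
13 | (1S,3aR,8aS)-1,4,4-trimethyl-8-methylidenedecahydroazulene-1-carboxylic acid | C=C1CCCC(C)(C)[C@@H]2CC[C@@](C(=O)O)(C)[C@H]12 | intermediate
14 | (5S)-5-{[(1S,2R,5S)-5-methyl-2-(propan-2-yl)cyclohexyl]oxy}furan-2(5H)-one | O=C1C=C[C@@H](O[C@H]2C[C@@H](C)CC[C@@H]2C(C)C)O1 | starting material
15 | (4R,5S)-4-Az-5-{[(1S,2R,5S)-5-methyl-2-(propan-2-yl)cyclohexyl]oxy}dihydrofuran-2(3H)-one | C=C1CCCC(C)(C)[C@@H]2CC[C@@](C)([C@@H]3[C@@H](O[C@H]4C[C@@H](C)CC[C@@H]4C(C)C)OC(=O)C3)[C@H]12 | intermediate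
16 | (3R,4R,5S)-4-Az-3-(hydroxymethyl)-5-(menthyloxy)dihydrofuran-2(3H)-one | C=C1CCCC(C)(C)[C@@H]2CC[C@@](C)([C@@H]3[C@@H](O[C@H]4C[C@@H](C)CC[C@@H]4C(C)C)OC(=O)[C@H]3CO)[C@H]12 | intermediate
17 | methyl (3R,4R,5S)-4-Az-5-methoxytetrahydrofuran-3-carboxylate | C=C1CCCC(C)(C)[C@@H]2CC[C@@](C)([C@@H]3[C@@H](OC)OC[C@@H]3C(=O)OC)[C@H]12 | intermediate
18 | (3R,4R,5S)-4-Az-5-methoxytetrahydrofuran-3-carbaldehyde | C=C1CCCC(C)(C)[C@@H]2CC[C@@](C)([C@@H]3[C@@H](OC)OC[C@@H]3C=O)[C@H]12 | intermediate
19 | (1R)-2,2,2-trichloro-1-[(3R,4R,5S)-4-Az-5-methoxytetrahydrofuran-3-yl]ethanol | C=C1CCCC(C)(C)[C@@H]2CC[C@@](C)([C@@H]3[C@@H](OC)OC[C@@H]3[C@@H](O)C(Cl)(Cl)Cl)[C@H]12 | intermediate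
20 | gem-dichloroepoxide from 19 (not isolated) | C=C1CCCC(C)(C)[C@@H]2CC[C@@](C)([C@@H]3[C@@H](OC)OC[C@@H]3[C@H]4OC4(Cl)Cl)[C@H]12 | intermediate
21 | (2S)-2-hydroxy-2-[(3R,4R,5S)-4-Az-5-methoxytetrahydrofuran-3-yl]acetic acid | C=C1CCCC(C)(C)[C@@H]2CC[C@@](C)([C@@H]3[C@@H](OC)OC[C@@H]3[C@H](O)C(=O)O)[C@H]12 | intermediate
22 | methyl (2S)-2-hydroxy-2-[(3R,4R,5S)-4-Az-5-methoxytetrahydrofuran-3-yl]acetate | C=C1CCCC(C)(C)[C@@H]2CC[C@@](C)([C@@H]3[C@@H](OC)OC[C@@H]3[C@H](O)C(=O)OC)[C@H]12 | intermediate
23 | methyl (2S)-2-acetoxy-2-[(3R,4R,5S)-4-Az-5-methoxytetrahydrofuran-3-yl]acetate | C=C1CCCC(C)(C)[C@@H]2CC[C@@](C)([C@@H]3[C@@H](OC)OC[C@@H]3[C@H](OC(C)=O)C(=O)OC)[C@H]12 | intermediate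
24 | methyl (2S)-2-acetoxy-2-[(3R,4R,5S)-4-Az-5-hydroxytetrahydrofuran-3-yl]acetate | C=C1CCCC(C)(C)[C@@H]2CC[C@@](C)([C@@H]3[C@@H](O)OC[C@@H]3[C@H](OC(C)=O)C(=O)OC)[C@H]12 | intermediate
25 | methyl (2S)-2-acetoxy-2-[(3R,4R,5R)-5-acetoxy-4-Az-tetrahydrofuran-3-yl]acetate (CNP0222222.1) | C=C1CCCC(C)(C)[C@@H]2CC[C@@](C)([C@@H]3[C@@H](OC(C)=O)OC[C@@H]3[C@H](OC(C)=O)C(=O)OC)[C@H]12 | target

**Step count and risks**

Total step count: 19. Longest linear sequence: 19 steps (1 to 25); 3 and 14 are purchased.

Steps most likely to fail:

1. Step 5. Homolysis of the C–I bond under irradiation, or closure to the crossed adduct, would erode the photocycloaddition. Fallback, from 5 back to 9: the classical enol-ester de Mayo sequence without the temporary ring. Dione 5 is O-acetylated (Ac2O, Et3N, DMAP) to 3-oxo-2-[(2E,4R)-4,8-dimethylnona-2,7-dien-4-yl]cyclopent-1-en-1-yl acetate F1. Irradiation at 350 nm gives the acetoxycyclobutane photoadduct F2, and K2CO3 in methanol cleaves the acetate and triggers the retro-aldol to dione 9. The facial relay of the iodoether is lost here, so 9 would have to be separated from its ring-fusion diastereomer.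

2. Step 6. Protonation of the retro-aldol enolate on the concave face, or enolisation afterwards, would give the trans ring fusion. Fallback, from 7 back to 9: the fragmentation is run with Zn and Me3SiCl in THF without a proton source, and the regiodefined enolate is isolated as the trimethylsilyl enol ether of the methylidene-site ketone F3. MeLi then regenerates the lithium enolate, which is protonated kinetically at −78 °C with a hindered phenol (2,6-di-tert-butyl-4-methylphenol) on the convex face to give cis-fused 9.

3. Step 14. Epimerisation α to the formyl group and low facial selectivity in the trichloromethide addition would give a mixture at the side-chain carbinol. Fallback, from 19 (as the epimer mixture) back to 19: Dess–Martin oxidation gives the trichloromethyl ketone F4. Reagent-controlled reduction with catecholborane and the (S)-B-butyl oxazaborolidine (Corey–Bakshi–Shibata reduction, as in the Corey–Link sequence) then returns the R carbinol 19.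

Further compounds
F1 | step 5 | 3-oxo-2-[(2E,4R)-4,8-dimethylnona-2,7-dien-4-yl]cyclopent-1-en-1-yl acetate | CC(C)=CCC[C@@](/C=C/C)(C)C1=C(OC(C)=O)CCC1=O
F2 | step 5 | tricyclic acetoxycyclobutane photoadduct (acetate of 8) | O=C1CC[C@@]2(OC(C)=O)C(C)(C)[C@@H]3CC[C@](C)(/C=C/C)[C@]123
F3 | step 6 | trimethylsilyl enol ether of the methylidene-site ketone of 9 (ring-fusion enol ether) | C/C=C/[C@@]1(C)CC[C@@H]2C1=C(O[Si](C)(C)C)CCC(=O)C2(C)C
F4 | step 14 | 2,2,2-trichloro-1-[(3R,4R,5S)-4-Az-5-methoxytetrahydrofuran-3-yl]ethanone | C=C1CCCC(C)(C)[C@@H]2CC[C@@](C)([C@@H]3[C@@H](OC)OC[C@@H]3C(=O)C(Cl)(Cl)Cl)[C@H]12
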